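## Retrosynthetic overview

1. The plan rests on the aryl ether bond O1–C7a of the dihydrofuran ring D. C7a is a ring B carbon next to C7–OMe and para to C5, so it can be carried as C–Br (activated by a C5 ester) and bonded to the oxygen of the C2 carbinol without touching any bond at C2 or C3.
2. Ring D is formed first: cis-dihydrobenzofuran 16 ⇐ anti bromo alcohol 15 by copper-catalysed intramolecular O-arylation. 15 ⇐ diol 14 ⇐ auxiliary-controlled anti aldol (C2–C3 bond, both stereocentres) of arylacetyl imide 10 and O-benzylvanillin 11.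
3. Ring B block 7 ⇐ methyl 4-amino-3-methoxybenzoate 1 by iodination, Sandmeyer bromination, then iodide-selective Negishi–Reformatsky coupling.
4. Ring E is formed second, on the C5 aldehyde 18: syn aldol–lactonisation with succinyl imide 21 (C4'–C5' bond, ring closed as a lactone), enolate hydroxylation (C3'), methylenation, hydroboration (C2') and B-alkyl Suzuki coupling with ring A bromide 34.
5. End game: fluoride removal of three silyl ethers, then neutral hydrogenolysis of the two phenol benzyl ethers.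

Key step: step 9

Assumption: the MgCl2-catalysed anti aldol is taken to run through the chelated Z-enolate, attacked on the face remote from the auxiliary benzyl group (the face used in enolate alkylation), so the (R)-auxiliary gives the (2S,3R) adduct; if the configuration found for 13 were the opposite, auxiliary 19 would replace 8.

Locants and abbreviations:
- Dihydrobenzofuran: O1, C2, C3, C3a, C4–C7, C7a.
- Ring E (oxolane): O1', C2' (benzyl-bearing), C3' (OH), C4' (CH2OH), C5' (aryl-bearing).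
- Ring A is the guaiacyl ring of the C2' benzyl group; ring C is the guaiacyl ring on C2.
- DBF = (2R,3R)-2-[4-(benzyloxy)-3-methoxyphenyl]-7-methoxy-3-{[(triisopropylsilyl)oxy]methyl}-2,3-dihydrobenzofuran-5-yl.
- TBS = tert-butyldimethylsilyl; TIPS = triisopropylsilyl.

## Route

Step 1
Reactants: 1 methyl 4-amino-3-methoxybenzoate
Product: 2 methyl 4-amino-3-iodo-5-methoxybenzoate
Conditions: NIS, MeCN, 0 °C to rt
Reagents that add atoms: N-iodosuccinimide, O=C1CCC(=O)N1I
Why: Electrophilic aromatic iodination, in which the amino group dominates the directing effects and its only free ortho position is attacked because the para position carries the ester.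

Step 2
Reactants: 2 methyl 4-amino-3-iodo-5-methoxybenzoate
Product: 4 methyl 4-bromo-3-iodo-5-methoxybenzoate, via diazonium bromide 3 (not isolated)
Conditions: NaNO2, 48% aq HBr, MeCN–H2O, 0 °C; then CuBr, 0 to 50 °C
Reagents that add atoms: sodium nitrite, [Na+].[O-]N=O (outer nitrogen of 3 only); hydrobromic acid, Br (bromide of 3, bromine of 4)
Why: Sandmeyer bromination installs the future leaving group at C7a, and it is placed before any C–C coupling because an ortho-aminoarylacetate would lactamise to an oxindole.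

Step 3
Reactants: 4 methyl 4-bromo-3-iodo-5-methoxybenzoate, 5 (2-tert-butoxy-2-oxoethyl)zinc chloride
Product: 6 methyl 4-bromo-3-(2-tert-butoxy-2-oxoethyl)-5-methoxybenzoate
Conditions: Pd(PPh3)4 (5 mol %), THF, 50 °C
Reagents that add atoms: none
Why: Negishi-type cross-coupling of a Reformatsky reagent, in which zerovalent palladium inserts much faster into C–I than into the doubly ortho-substituted C–Br bond and the neutral zinc enolate spares the methyl ester.

Step 4
Reactants: 6 methyl 4-bromo-3-(2-tert-butoxy-2-oxoethyl)-5-methoxybenzoate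
Product: 7 [2-bromo-3-methoxy-5-(methoxycarbonyl)phenyl]acetic acid
Conditions: TFA–CH2Cl2 (1:3), rt
Reagents that add atoms: none
Why: Acidolysis of the tert-butyl ester (loss of isobutene through the tert-butyl cation) frees the acid while the methyl ester and aryl bromide are inert.

Step 5
Reactants: 7 [2-bromo-3-methoxy-5-(methoxycarbonyl)phenyl]acetic acid, 8 (R)-4-benzyl-1,3-oxazolidin-2-one
Product: 10 methyl 3-{2-[(4R)-4-benzyl-2-oxo-1,3-oxazolidin-3-yl]-2-oxoethyl}-4-bromo-5-methoxybenzoate, via mixed pivalic anhydride 9 (not isolated)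
Conditions: PivCl, Et3N, THF, −20 °C; then LiCl, 8, −20 °C to rt
Reagents that add atoms: pivaloyl chloride, CC(C)(C)C(=O)Cl (pivaloyl group of 9 only)
Why: N-acylation of the Evans auxiliary through a mixed anhydride with LiCl activation, which avoids strong base next to the acidic benzylic CH2.

Step 6
Reactants: 10 methyl 3-{2-[(4R)-4-benzyl-2-oxo-1,3-oxazolidin-3-yl]-2-oxoethyl}-4-bromo-5-methoxybenzoate, 11 4-(benzyloxy)-3-methoxybenzaldehyde
Product: 13 methyl 3-{(2S,3R)-1-[(4R)-4-benzyl-2-oxo-1,3-oxazolidin-3-yl]-3-[4-(benzyloxy)-3-methoxyphenyl]-3-hydroxy-1-oxopropan-2-yl}-4-bromo-5-methoxybenzoate (anti aldol), via trimethylsilyl ether 12 (not isolated)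
Conditions: MgCl2 (20 mol %), Et3N, TMSCl, EtOAc, rt; then TFA (cat.), MeOH, 0 °C
Reagents that add atoms: chlorotrimethylsilane, C[Si](C)(C)Cl (silyl group of 12 only)
Why: MgCl2-catalysed direct anti aldol of an N-acyloxazolidinone by soft enolisation, in which the chelated Z-magnesium enolate should be attacked by the non-enolisable aldehyde on the face remote from the auxiliary benzyl group through a boat-like transition state, setting the future C3 (2S) and C2 (3R) in the anti relation, while silylation of the aldolate turns the catalyst over and blocks the retro-aldol.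

Step 7
Reactants: 13 anti aldol adduct
Product: 14 methyl 3-{(1R,2R)-1-[4-(benzyloxy)-3-methoxyphenyl]-1,3-dihydroxypropan-2-yl}-4-bromo-5-methoxybenzoate
Conditions: NaBH4, THF–H2O (4:1), 0 °C to rt
Reagents that add atoms: none
Why: Reductive removal of the auxiliary with borohydride in wet THF, in which the imide carbonyl is reduced while the benzoate ester is not attacked by NaBH4, and the near-neutral medium should leave the acidic α-aryl stereocentre unchanged.

Step 8
Reactants: 14 anti diol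
Product: 15 methyl 3-{(1R,2R)-1-[4-(benzyloxy)-3-methoxyphenyl]-1-hydroxy-3-[(triisopropylsilyl)oxy]propan-2-yl}-4-bromo-5-methoxybenzoate
Conditions: TIPSCl, imidazole, CH2Cl2–DMF, 0 °C
Reagents that add atoms: chlorotriisopropylsilane, CC(C)[Si](Cl)(C(C)C)C(C)C
Why: Sterically controlled monosilylation, in which the bulky chlorosilane reacts at the primary hydroxyl and leaves the hindered benzylic hydroxyl free for the ring closure.

Step 9
Reactants: 15 anti bromo alcohol
Product: 16 methyl (2R,3R)-2-[4-(benzyloxy)-3-methoxyphenyl]-7-methoxy-3-{[(triisopropylsilyl)oxy]methyl}-2,3-dihydrobenzofuran-5-carboxylate (cis)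
Conditions: CuI (20 mol %), 3,4,7,8-tetramethyl-1,10-phenanthroline (40 mol %), Cs2CO3 (2 equiv), 4 Å MS, toluene, 110 °C, Ar
Reagents that add atoms: none
Why: Cs2CO3 deprotonates the benzylic carbinol, the alkoxide binds phenanthroline-ligated monovalent copper, the C7a–Br bond (activated by the para ester) adds oxidatively to give a six-membered oxacupracycle of trivalent copper, and reductive elimination forms O1–C7a. The closest known reaction type is the intramolecular Ullmann O-arylation of 2-(2-haloaryl)ethanols to 2,3-dihydrobenzofurans. Ring D closes in the 5-exo mode (formally 5-exo-trig at C7a, the C–Br bond lying outside the new ring). No stereocentre is created, and because no bond at the two sp3 centres is broken, the (1R,2R)-anti array is carried with retention into the cis-(2R,3R) ring. The selectivity needed is between the two oxygens, each of which could close a five-membered ring, and it is secured by masking the primary one as a TIPS ether, whose bulk should suppress the O-to-O silyl shift to the caesium alkoxide that a smaller silyl group could undergo at this temperature. Copper alkoxides are far less prone to β-hydride elimination than palladium alkoxides, so oxidation of the benzylic carbinol to the ketone should not compete.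

Step 10
Reactants: 16 cis-dihydrobenzofuran ester
Product: 17 DBF-methanol
Conditions: DIBAL-H (2.5 equiv), CH2Cl2, −78 °C; aq Rochelle salt
Reagents that add atoms: none
Why: Hydride reduction of the aryl ester to the benzylic alcohol, to which silyl, benzyl and aryl ethers are inert.

Step 11
Reactants: 17 DBF-methanol
Product: 18 DBF-carbaldehyde
Conditions: MnO2, CH2Cl2, rt
Reagents that add atoms: none
Why: MnO2 oxidation of a benzylic alcohol stops at the aldehyde and is neutral, so the acid-sensitive cis-C2–O1 benzylic ether is not put at risk.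

Step 12
Reactants: 19 (S)-4-benzyl-1,3-oxazolidin-2-one, 20 methyl 4-chloro-4-oxobutanoate
Product: 21 methyl 4-[(4S)-4-benzyl-2-oxo-1,3-oxazolidin-3-yl]-4-oxobutanoate
Conditions: Et3N, DMAP (cat.), CH2Cl2, 0 °C to rt
Reagents that add atoms: none
Why: DMAP-catalysed N-acylation of the oxazolidinone by the acid chloride.

Step 13
Reactants: 18 DBF-carbaldehyde, 21 succinyl imide
Product: 24 (4S)-4-benzyl-3-{[(2S,3S)-2-DBF-5-oxooxolan-3-yl]carbonyl}-1,3-oxazolidin-2-one (2,3-trans lactone), via boron enolate 22 (not isolated), via boron aldolate 23 (not isolated)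
Conditions: 21, Bu2BOTf, iPr2NEt, CH2Cl2, 0 °C; 18, −78 °C to rt; then pH 7 buffer, H2O2, MeOH, 0 °C
Reagents that add atoms: dibutylboron triflate, CCCCB(CCCC)OS(=O)(=O)C(F)(F)F (boryl group of 22 and 23 only)
Why: Evans syn aldol, in which the imide side is enolised selectively to the Z-boron enolate, the Zimmerman–Traxler chair under control of the (S)-auxiliary sets C4' and C5' as the (S,S)-syn pair, and the aldolate should close on the methyl ester to give the 4',5'-trans lactone that already contains ring E.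

Step 14
Reactants: 24 lactone imide
Product: 26 (2S,3S)-2-DBF-5-oxooxolane-3-carboxylic acid, via lithium percarboxylate 25 (not isolated)
Conditions: LiOH, H2O2, THF–H2O, 0 °C; Na2SO3; 1 M HCl to pH 3, 0 °C
Reagents that add atoms: hydrogen peroxide, OO (peroxy oxygens of 25, hydroxyl oxygen of 26); lithium hydroxide, [Li+].[OH-] (lithium of 25 only)
Why: Hydroperoxide cleavage of the imide, in which LiOOH attacks the exocyclic carbonyl, sulfite reduces the peracid, and any opened lactone recloses on the brief acidification.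

Step 15
Reactants: 26 lactone acid
Product: 27 (4R,5S)-5-DBF-4-(hydroxymethyl)oxolan-2-one
Conditions: BH3·SMe2, THF, 0 °C to rt; then H2O
Reagents that add atoms: none
Why: Chemoselective borane reduction of the carboxylic acid through its acyloxyborane leaves the lactone alone, and the non-basic medium prevents translactonisation to the primary hydroxyl.

Step 16
Reactants: 27 hydroxymethyl lactone
Product: 28 (4R,5S)-4-{[(tert-butyldimethylsilyl)oxy]methyl}-5-DBF-oxolan-2-one
Conditions: TBSCl, imidazole, DMF, 0 °C to rt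
Reagents that add atoms: tert-butylchlorodimethylsilane, CC(C)(C)[Si](C)(C)Cl
Why: Silylation of the primary alcohol removes the translactonisation pathway and the acidic proton before enolate chemistry.

Step 17
Reactants: 28 silyloxymethyl lactone
Product: 30 (3S,4S,5S)-4-{[(tert-butyldimethylsilyl)oxy]methyl}-5-DBF-3-hydroxyoxolan-2-one, via potassium enolate 29 (not isolated)
Conditions: KHMDS, THF, −78 °C; 3-phenyl-2-(phenylsulfonyl)oxaziridine, −78 °C; AcOH
Reagents that add atoms: potassium hexamethyldisilazide, C[Si](C)(C)[N-][Si](C)(C)C.[K+] (potassium of 29 only); 3-phenyl-2-(phenylsulfonyl)-1,2-oxaziridine, O=S(=O)(c1ccccc1)N1OC1c1ccccc1 (hydroxyl oxygen)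
Why: Davis enolate hydroxylation, in which the oxaziridine approaches the lactone enolate anti to the adjacent C4' silyloxymethyl group and so sets C3' (S), trans to C4'.

Step 18
Reactants: 30 α-hydroxy lactone
Product: 31 (3S,4R,5S)-3-[(tert-butyldimethylsilyl)oxy]-4-{[(tert-butyldimethylsilyl)oxy]methyl}-5-DBF-oxolan-2-one
Conditions: TBSOTf, 2,6-lutidine, CH2Cl2, −78 to 0 °C
Reagents that add atoms: tert-butyldimethylsilyl triflate, CC(C)(C)[Si](C)(C)OS(=O)(=O)C(F)(F)F
Why: Silylation of the hindered secondary hydroxyl with the silyl triflate under lutidine buffering gives a bulky group that will later shield one face of C2'.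

Step 19
Reactants: 31 bis-silylated lactone
Product: 32 (3S,4R,5S)-3-[(tert-butyldimethylsilyl)oxy]-4-{[(tert-butyldimethylsilyl)oxy]methyl}-5-DBF-2-methylideneoxolane
Conditions: Cp2TiMe2, toluene, 70 °C, dark
Reagents that add atoms: dimethyltitanocene Cp2TiMe2, C[Ti+2]C.c1cc[cH-]c1.c1cc[cH-]c1 (the CH2 carbon)
Why: Petasis methylenation, in which thermally formed Cp2Ti=CH2 converts the lactone carbonyl into the exocyclic enol ether by cycloaddition and cycloreversion under neutral conditions, as established for protected sugar lactones.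

Step 20
Reactants: 33 4-bromo-2-methoxyphenol
Product: 34 1-(benzyloxy)-4-bromo-2-methoxybenzene
Conditions: BnBr, K2CO3, DMF, rt
Reagents that add atoms: benzyl bromide, BrCc1ccccc1
Why: Williamson ether synthesis on the phenoxide.

Step 21
Reactants: 32 exocyclic enol ether, 34 1-(benzyloxy)-4-bromo-2-methoxybenzene
Product: 36 (2S,3S,4R,5S)-2-[4-(benzyloxy)-3-methoxybenzyl]-3-[(tert-butyldimethylsilyl)oxy]-4-{[(tert-butyldimethylsilyl)oxy]methyl}-5-DBF-oxolane, via B-alkyl-9-BBN 35 (not isolated)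
Conditions: 9-BBN-H, THF, 0 °C to rt; then 34, PdCl2(dppf) (5 mol %), 3 M aq K3PO4, DMF, 50 °C
Reagents that add atoms: 9-borabicyclo[3.3.1]nonane, B1C2CCCC1CCC2 (boryl group of 35 only)
Why: Hydroboration of an exocyclic enol ether followed by B-alkyl Suzuki–Miyaura coupling, in which boron goes to the terminal carbon and 9-BBN should approach the face opposite the adjacent C3' silyloxy group and the C5' aryl group, placing H on that face and setting C2' (S) with the new CH2 cis to C3'–O, after which the coupling joins CH2 to ring A without touching C2'.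

Step 22
Reactants: 36 fully protected sesquineolignan
Product: 37 (2S,3S,4S,5S)-2-[4-(benzyloxy)-3-methoxybenzyl]-5-{(2R,3R)-2-[4-(benzyloxy)-3-methoxyphenyl]-3-(hydroxymethyl)-7-methoxy-2,3-dihydrobenzofuran-5-yl}-4-(hydroxymethyl)oxolan-3-ol
Conditions: TBAF, THF, 0 °C to rt
Reagents that add atoms: none
Why: Fluoride desilylation of all three silyl ethers is done while both phenols are still benzylated, so no phenoxide para to C2 can open ring D through a quinone methide and erode the cis relation.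

Step 23
Reactants: 37 bis(benzyl ether) triol
Product: 38 CNP0179668.1, (2S,3S,4S,5S)-2-(4-hydroxy-3-methoxybenzyl)-5-[(2R,3R)-2-(4-hydroxy-3-methoxyphenyl)-3-(hydroxymethyl)-7-methoxy-2,3-dihydrobenzofuran-5-yl]-4-(hydroxymethyl)oxolan-3-ol
Conditions: H2 (1 atm), 10% Pd/C, EtOAc–EtOH, rt, stopped after uptake of 2 equiv
Reagents that add atoms: none
Why: Catalytic hydrogenolysis under neutral conditions, in which the unhindered primary benzylic C–O bonds of the two phenol benzyl ethers should be cleaved well before the secondary, ring-bound benzylic C–O bonds at C2 and C5'.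

## Compound list

1 | methyl 4-amino-3-methoxybenzoate | COC(=O)c1ccc(N)c(OC)c1 | starting material
2 | methyl 4-amino-3-iodo-5-methoxybenzoate | COC(=O)c1cc(I)c(N)c(OC)c1 | intermediate
3 | 2-iodo-6-methoxy-4-(methoxycarbonyl)benzenediazonium bromide | COC(=O)c1cc(I)c([N+]#N)c(OC)c1.[Br-] | intermediate
4 | methyl 4-bromo-3-iodo-5-methoxybenzoate | COC(=O)c1cc(I)c(Br)c(OC)c1 | intermediate
5 | (2-tert-butoxy-2-oxoethyl)zinc chloride | CC(C)(C)OC(=O)C[Zn]Cl | starting material
6 | methyl 4-bromo-3-(2-tert-butoxy-2-oxoethyl)-5-methoxybenzoate | COC(=O)c1cc(CC(=O)OC(C)(C)C)c(Br)c(OC)c1 | intermediate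
7 | [2-bromo-3-methoxy-5-(methoxycarbonyl)phenyl]acetic acid | COC(=O)c1cc(CC(=O)O)c(Br)c(OC)c1 | intermediate
8 | (R)-4-benzyl-1,3-oxazolidin-2-one | O=C1N[C@H](Cc2ccccc2)CO1 | starting material
9 | mixed anhydride of 7 and pivalic acid | COC(=O)c1cc(CC(=O)OC(=O)C(C)(C)C)c(Br)c(OC)c1 | intermediate
10 | methyl 3-{2-[(4R)-4-benzyl-2-oxo-1,3-oxazolidin-3-yl]-2-oxoethyl}-4-bromo-5-methoxybenzoate | COC(=O)c1cc(CC(=O)N2[C@H](Cc3ccccc3)COC2=O)c(Br)c(OC)c1 | intermediate
11 | 4-(benzyloxy)-3-methoxybenzaldehyde | COc1cc(C=O)ccc1OCc1ccccc1 | starting material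
12 | O-trimethylsilyl ether of 13 | C[Si](C)(C)O[C@@H](c1ccc(OCc2ccccc2)c(OC)c1)[C@@H](C(=O)N1[C@H](Cc2ccccc2)COC1=O)c1cc(C(=O)OC)cc(OC)c1Br | intermediate
13 | (2S,3R)-anti aldol adduct on the (4R)-auxiliary | O[C@@H](c1ccc(OCc2ccccc2)c(OC)c1)[C@@H](C(=O)N1[C@H](Cc2ccccc2)COC1=O)c1cc(C(=O)OC)cc(OC)c1Br | intermediate
14 | methyl 3-{(1R,2R)-1-[4-(benzyloxy)-3-methoxyphenyl]-1,3-dihydroxypropan-2-yl}-4-bromo-5-methoxybenzoate | O[C@@H](c1ccc(OCc2ccccc2)c(OC)c1)[C@@H](CO)c1cc(C(=O)OC)cc(OC)c1Br | intermediate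
15 | methyl 3-{(1R,2R)-1-[4-(benzyloxy)-3-methoxyphenyl]-1-hydroxy-3-[(triisopropylsilyl)oxy]propan-2-yl}-4-bromo-5-methoxybenzoate | O[C@@H](c1ccc(OCc2ccccc2)c(OC)c1)[C@@H](CO[Si](C(C)C)(C(C)C)C(C)C)c1cc(C(=O)OC)cc(OC)c1Br | intermediate
16 | methyl (2R,3R)-2-[4-(benzyloxy)-3-methoxyphenyl]-7-methoxy-3-{[(triisopropylsilyl)oxy]methyl}-2,3-dihydrobenzofuran-5-carboxylate | COC(=O)c1cc(OC)c2c(c1)[C@H](CO[Si](C(C)C)(C(C)C)C(C)C)[C@H](c1ccc(OCc3ccccc3)c(OC)c1)O2 | intermediate
17 | DBF-methanol | OCc1cc(OC)c2c(c1)[C@H](CO[Si](C(C)C)(C(C)C)C(C)C)[C@H](c1ccc(OCc3ccccc3)c(OC)c1)O2 | intermediate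
18 | DBF-carbaldehyde | O=Cc1cc(OC)c2c(c1)[C@H](CO[Si](C(C)C)(C(C)C)C(C)C)[C@H](c1ccc(OCc3ccccc3)c(OC)c1)O2 | intermediate
19 | (S)-4-benzyl-1,3-oxazolidin-2-one | O=C1N[C@@H](Cc2ccccc2)CO1 | starting material
20 | methyl 4-chloro-4-oxobutanoate | COC(=O)CCC(=O)Cl | starting material
21 | methyl 4-[(4S)-4-benzyl-2-oxo-1,3-oxazolidin-3-yl]-4-oxobutanoate | COC(=O)CCC(=O)N1[C@@H](Cc2ccccc2)COC1=O | intermediate
22 | Z-dibutylboron enolate of 21 | COC(=O)C/C=C(\OB(CCCC)CCCC)N1[C@@H](Cc2ccccc2)COC1=O | intermediate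
23 | methyl (3S,4S)-3-{[(4S)-4-benzyl-2-oxo-1,3-oxazolidin-3-yl]carbonyl}-4-[(dibutylboranyl)oxy]-4-DBF-butanoate | CCCCB(CCCC)O[C@H](c1cc(OC)c2c(c1)[C@H](CO[Si](C(C)C)(C(C)C)C(C)C)[C@H](c1ccc(OCc3ccccc3)c(OC)c1)O2)[C@@H](C(=O)N1[C@@H](Cc2ccccc2)COC1=O)CC(=O)OC | intermediate
24 | (4S)-4-benzyl-3-{[(2S,3S)-2-DBF-5-oxooxolan-3-yl]carbonyl}-1,3-oxazolidin-2-one | O=C1O[C@H](c2cc(OC)c3c(c2)[C@H](CO[Si](C(C)C)(C(C)C)C(C)C)[C@H](c2ccc(OCc4ccccc4)c(OC)c2)O3)[C@@H](C(=O)N2[C@@H](Cc3ccccc3)COC2=O)C1 | intermediate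
25 | lithium (2S,3S)-2-DBF-5-oxooxolane-3-carboperoxoate | O=C1O[C@H](c2cc(OC)c3c(c2)[C@H](CO[Si](C(C)C)(C(C)C)C(C)C)[C@H](c2ccc(OCc4ccccc4)c(OC)c2)O3)[C@@H](C(=O)O[O-])C1.[Li+] | intermediate
26 | (2S,3S)-2-DBF-5-oxooxolane-3-carboxylic acid | O=C1O[C@H](c2cc(OC)c3c(c2)[C@H](CO[Si](C(C)C)(C(C)C)C(C)C)[C@H](c2ccc(OCc4ccccc4)c(OC)c2)O3)[C@@H](C(=O)O)C1 | intermediate
27 | (4R,5S)-5-DBF-4-(hydroxymethyl)oxolan-2-one | O=C1O[C@H](c2cc(OC)c3c(c2)[C@H](CO[Si](C(C)C)(C(C)C)C(C)C)[C@H](c2ccc(OCc4ccccc4)c(OC)c2)O3)[C@@H](CO)C1 | intermediate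
28 | (4R,5S)-4-{[(TBS)oxy]methyl}-5-DBF-oxolan-2-one | O=C1O[C@H](c2cc(OC)c3c(c2)[C@H](CO[Si](C(C)C)(C(C)C)C(C)C)[C@H](c2ccc(OCc4ccccc4)c(OC)c2)O3)[C@@H](CO[Si](C)(C)C(C)(C)C)C1 | intermediate
29 | potassium enolate of 28 | [O-]C1O[C@H](c2cc(OC)c3c(c2)[C@H](CO[Si](C(C)C)(C(C)C)C(C)C)[C@H](c2ccc(OCc4ccccc4)c(OC)c2)O3)[C@@H](CO[Si](C)(C)C(C)(C)C)C=1.[K+] | intermediate
30 | (3S,4S,5S)-4-{[(TBS)oxy]methyl}-5-DBF-3-hydroxyoxolan-2-one | O=C1O[C@H](c2cc(OC)c3c(c2)[C@H](CO[Si](C(C)C)(C(C)C)C(C)C)[C@H](c2ccc(OCc4ccccc4)c(OC)c2)O3)[C@@H](CO[Si](C)(C)C(C)(C)C)[C@@H]1O | intermediate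
31 | (3S,4R,5S)-3-[(TBS)oxy]-4-{[(TBS)oxy]methyl}-5-DBF-oxolan-2-one | O=C1O[C@H](c2cc(OC)c3c(c2)[C@H](CO[Si](C(C)C)(C(C)C)C(C)C)[C@H](c2ccc(OCc4ccccc4)c(OC)c2)O3)[C@@H](CO[Si](C)(C)C(C)(C)C)[C@@H]1O[Si](C)(C)C(C)(C)C | intermediate
32 | (3S,4R,5S)-3-[(TBS)oxy]-4-{[(TBS)oxy]methyl}-5-DBF-2-methylideneoxolane | C=C1O[C@H](c2cc(OC)c3c(c2)[C@H](CO[Si](C(C)C)(C(C)C)C(C)C)[C@H](c2ccc(OCc4ccccc4)c(OC)c2)O3)[C@@H](CO[Si](C)(C)C(C)(C)C)[C@@H]1O[Si](C)(C)C(C)(C)C | intermediate
33 | 4-bromo-2-methoxyphenol | COc1cc(Br)ccc1O | starting material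
34 | 1-(benzyloxy)-4-bromo-2-methoxybenzene | COc1cc(Br)ccc1OCc1ccccc1 | intermediate
35 | (2S,3S,4R,5S)-2-[(9-borabicyclo[3.3.1]nonan-9-yl)methyl]-3-[(TBS)oxy]-4-{[(TBS)oxy]methyl}-5-DBF-oxolane | C(B1C2CCCC1CCC2)[C@@H]1O[C@H](c2cc(OC)c3c(c2)[C@H](CO[Si](C(C)C)(C(C)C)C(C)C)[C@H](c2ccc(OCc4ccccc4)c(OC)c2)O3)[C@@H](CO[Si](C)(C)C(C)(C)C)[C@@H]1O[Si](C)(C)C(C)(C)C | intermediate
36 | (2S,3S,4R,5S)-2-[4-(benzyloxy)-3-methoxybenzyl]-3-[(TBS)oxy]-4-{[(TBS)oxy]methyl}-5-DBF-oxolane | COc1cc(C[C@@H]2O[C@H](c3cc(OC)c4c(c3)[C@H](CO[Si](C(C)C)(C(C)C)C(C)C)[C@H](c3ccc(OCc5ccccc5)c(OC)c3)O4)[C@@H](CO[Si](C)(C)C(C)(C)C)[C@@H]2O[Si](C)(C)C(C)(C)C)ccc1OCc1ccccc1 | intermediate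
37 | bis(O-benzyl) ether of the target, (2S,3S,4S,5S) in ring E and (2R,3R) in ring D | COc1cc(C[C@@H]2O[C@H](c3cc(OC)c4c(c3)[C@H](CO)[C@H](c3ccc(OCc5ccccc5)c(OC)c3)O4)[C@@H](CO)[C@@H]2O)ccc1OCc1ccccc1 | intermediate
38 | CNP0179668.1 | COc1cc(C[C@@H]2O[C@H](c3cc(OC)c4c(c3)[C@H](CO)[C@H](c3ccc(O)c(OC)c3)O4)[C@@H](CO)[C@@H]2O)ccc1O | target

## Step count and risks

Total steps: 23. Longest linear sequence: 21 (steps 1–11, 13–19 and 21–23, from compound 1).

**Step 9 (key step).**
- What may go wrong: oxidative addition at the doubly ortho-substituted C7a–Br bond may be slow at the temperature required. Silyl transfer from the primary to the secondary oxygen (followed by closure through the wrong oxygen) and protodebromination could then compete.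
- Fallback: it sets out from 15 and returns at 16.
- Miyaura borylation of 15 (B2pin2, PdCl2(dppf), KOAc, dioxane, 80 °C) would give the aryl pinacol boronate F1.
- An intramolecular Chan–Lam etherification (Cu(OAc)2, DMAP, 4 Å MS, O2, CH2Cl2, rt) then joins the free C2 hydroxyl to C7a and gives 16.
- The same O1–C7a bond is made, but the arene is now the nucleophilic partner and the closure runs at room temperature without carbonate base, which removes the driving force for silyl migration.

**Step 6.**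
- What may go wrong: the bulky ortho-bromoaryl group on the enolate may erode the anti/syn and facial selectivity, and reversible addition before silylation may level the ratio.
- Fallback: it sets out from 7 (through 9) and F8 and returns at 14.
- Acylation of auxiliary F8 by 9 gives the arylacetyl imide F2.
- Bu2BOTf and iPr2NEt convert it into the Z-boron enolate F3.
- F3 is added at −78 °C to aldehyde 11 precomplexed with Et2AlCl. The open transition state of this Lewis-acid-mediated aldol favours the anti relation, while the non-chelated enolate keeps the well-established facial bias of the boron aldol.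
- The fallback is written for the auxiliary enantiomer that gives the (2S,3R)-anti adduct F4. NaBH4 in wet THF then releases diol 14.

**Step 21.**
- What may go wrong: β-alkoxy elimination from the alkylborane under the warm basic coupling conditions, and slow transfer of the hindered alkyl group to palladium bearing an electron-rich aryl group.
- Fallback: it sets out from 32 (through 35) and 34 and returns at 36, with the polarity of the C–C bond formation reversed.
- Borane 35 is oxidised at 0 °C (NaBO3, THF–H2O) to the primary alcohol F5.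
- F5 is converted (Tf2O, 2,6-lutidine, CH2Cl2, −78 °C) into the primary triflate F6.
- Bromide 34 gives with Mg in THF the arylmagnesium bromide F7.
- A copper-catalysed Grignard–triflate coupling (CuBr·SMe2 cat., THF, −30 to 0 °C) joins F6 and F7 to give 36.

## Further compounds

F1 | step 9 | methyl 3-{(1R,2R)-1-[4-(benzyloxy)-3-methoxyphenyl]-1-hydroxy-3-[(triisopropylsilyl)oxy]propan-2-yl}-5-methoxy-4-(4,4,5,5-tetramethyl-1,3,2-dioxaborolan-2-yl)benzoate | O[C@@H](c1ccc(OCc2ccccc2)c(OC)c1)[C@@H](CO[Si](C(C)C)(C(C)C)C(C)C)c1cc(C(=O)OC)cc(OC)c1B1OC(C)(C)C(C)(C)O1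
F2 | step 6 | methyl 3-[2-(4-benzyl-2-oxo-1,3-oxazolidin-3-yl)-2-oxoethyl]-4-bromo-5-methoxybenzoate | COC(=O)c1cc(CC(=O)N2C(Cc3ccccc3)COC2=O)c(Br)c(OC)c1
F3 | step 6 | Z-dibutylboron enolate of F2 | COC(=O)c1cc(/C=C(\OB(CCCC)CCCC)N2C(Cc3ccccc3)COC2=O)c(Br)c(OC)c1
F4 | step 6 | (2S,3R)-anti aldol adduct on auxiliary F8 | O[C@@H](c1ccc(OCc2ccccc2)c(OC)c1)[C@@H](C(=O)N1C(Cc2ccccc2)COC1=O)c1cc(C(=O)OC)cc(OC)c1Br
F5 | step 21 | {(2S,3S,4R,5S)-3-[(TBS)oxy]-4-{[(TBS)oxy]methyl}-5-DBF-oxolan-2-yl}methanol | OC[C@@H]1O[C@H](c2cc(OC)c3c(c2)[C@H](CO[Si](C(C)C)(C(C)C)C(C)C)[C@H](c2ccc(OCc4ccccc4)c(OC)c2)O3)[C@@H](CO[Si](C)(C)C(C)(C)C)[C@@H]1O[Si](C)(C)C(C)(C)C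
F6 | step 21 | trifluoromethanesulfonate of F5 | O=S(=O)(OC[C@@H]1O[C@H](c2cc(OC)c3c(c2)[C@H](CO[Si](C(C)C)(C(C)C)C(C)C)[C@H](c2ccc(OCc4ccccc4)c(OC)c2)O3)[C@@H](CO[Si](C)(C)C(C)(C)C)[C@@H]1O[Si](C)(C)C(C)(C)C)C(F)(F)F
F7 | step 21 | [4-(benzyloxy)-3-methoxyphenyl]magnesium bromide | COc1cc([Mg]Br)ccc1OCc1ccccc1
F8 | step 6 | 4-benzyl-1,3-oxazolidin-2-one (one enantiomer; auxiliary stereocentre left unspecified in the SMILES here and in F2–F4) | O=C1NC(Cc2ccccc2)CO1
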